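**Plan**

Cuts, in retrosynthetic order: the ethyl ester; the sp3–sp2 bond C2'–C3' of the side chain, which divides the target into an oxane core with a two-carbon arm and an (E)-alkenyl iodide carrying the (R)-allylic alcohol; the exocyclic methylene of the acrylate; and, inside the core, the ring bonds C3–C4 and O1–C6 together.
Enabling feature: in the 2,5-disubstituted oxane ring, C6 is a bare O–CH2 and C4 a bare CH2, both on the C5 methine. Raised to the aldehyde level, C4–C5–C6 is a 2-substituted acrolein (C4 the radical acceptor, C6 the carbonyl that O1 closes on, C5–H epimerizable), and C3–C2(O1)–Cα–CO2 is the chain of a commercial (S)-4-halo-3-hydroxybutanoate.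
Forward: the oxane ring arises in one operation by radical conjugate addition and lactolization; the lactol hydroxyl is then removed with a silane, the acetate arm is methylenated and the chloroethyl arm becomes an iodide. The side chain is built from a C5 alkynol and a C8 methyl ketone; a Negishi coupling joins the halves and saponification ends the route.
Stereochemistry: C2 comes from the chiral-pool hydroxy ester and is never touched; C5 is set by thermodynamic epimerization of the lactol to the trans-2,5-diequatorial ring; the carbinol carbon by CBS reduction; the E alkene by syn-carboalumination.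

Key step: step 3

Remark: ring atoms are numbered O1, C2 (carries the acrylate), C3, C4, C5 (carries the side chain), C6, and side-chain atoms C1' to C13' from the ring; the chloro aldehyde used in step 2 is taken as the commercial compound (it can also be freed from its commercial dimethyl acetal).

**Route**

Step 1
Reactants: 1 ethyl (3S)-4-chloro-3-hydroxybutanoate
Product: 2 ethyl (3S)-3-hydroxy-4-iodobutanoate
Conditions: NaI (3 equiv), 2-butanone, 80 °C, dark
Reagents that add atoms: sodium iodide, [Na+].[I-]
Why: Finkelstein halide exchange (SN2 at the primary carbon, driven by precipitation of NaCl) gives the iodide needed for fast halogen-atom abstraction, and the carbinol stereocentre is not involved.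

Step 2
Reactants: 3 4-chlorobutanal; 4 formaldehyde (37 % in water)
Product: 5 4-chloro-2-methylidenebutanal
Conditions: pyrrolidine (10 mol %), EtCO2H (10 mol %), iPrOH, 45 °C
Reagents that add atoms: none
Why: Amine-catalysed Mannich condensation and elimination (α-methylenation of an aldehyde), in which the enamine of 3 adds to the formaldehyde-derived iminium ion and loses the amine much faster than it could be alkylated by the primary chloride.

Step 3
Reactants: 2 ethyl (3S)-3-hydroxy-4-iodobutanoate; 5 4-chloro-2-methylidenebutanal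
Product: 8 ethyl 2-[(2R,5R,6RS)-5-(2-chloroethyl)-6-hydroxyoxan-2-yl]acetate, via open-chain hydroxy aldehyde 6 (not isolated), via C5-epimeric lactol mixture 7 (not isolated)
Conditions: (Me3Si)3SiH (1.2 equiv, slow addition), AIBN (10 mol %), 5 (2 equiv), PhMe, 80 °C; evaporation; then pyrrolidine (20 mol %), AcOH (20 mol %), CH2Cl2, 23 °C
Reagents that add atoms: none
Why: Mechanism: the silyl radical takes iodine from 2 (much faster than chlorine from 5 or 6), the nucleophilic primary β-hydroxyalkyl radical adds to the unsubstituted CH2 terminus (C4) of the electron-poor 2-substituted acrolein 5 to form C3–C4, the α-formyl radical takes hydrogen from the silane to give 6 and carry the chain, and the δ-hydroxyl then adds to the aldehyde to form O1–C6. The closest known reaction type is the Giese radical conjugate addition of alkyl iodides to enals under silane mediation followed by spontaneous lactol formation of the δ-hydroxy aldehyde. The oxane ring closes by 6-exo-trig hemiacetalization. C2 is carried over unchanged from the (S)-hydroxy ester; C5 is created without control in the hydrogen-atom transfer, but it is α to the masked aldehyde, so the pyrrolidinium acetate buffer epimerizes it through the enamine of the open form until the chair with the C2 acetate arm and the C5 chloroethyl arm both equatorial (trans-2,5, lactol 8) should predominate, and recovered cis-lactol can be returned to the buffer; the anomeric centre C6 stays a mixture and is removed in step 4. The step needs halogen selectivity (secured by the weak C–I bond against the C–Cl bonds), addition before reduction of the alkyl radical (secured by slow addition of the silane and an excess of 5), and a thermodynamic bias at C5 (secured by the strong equatorial preference of the C2 arm next to the ring oxygen, which anchors the chair so that the C5 arm alone decides the equilibrium).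

Step 4
Reactants: 8 ethyl 2-[(2R,5R,6RS)-5-(2-chloroethyl)-6-hydroxyoxan-2-yl]acetate
Product: 9 ethyl 2-[(2R,5R)-5-(2-chloroethyl)oxan-2-yl]acetate
Conditions: Et3SiH (3 equiv), CF3CO2H (5 equiv), CH2Cl2, −40 → 0 °C
Reagents that add atoms: none
Why: Ionic hydrogenation of the lactol (loss of water to the cyclic oxocarbenium ion, then hydride transfer from the silane) turns C6 into the ring O–CH2 without creating a stereocentre and leaves C2, C5, the ester and the chloride untouched.

Step 5
Reactants: 9 ethyl 2-[(2R,5R)-5-(2-chloroethyl)oxan-2-yl]acetate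
Product: 10 ethyl 2-[(2R,5R)-5-(2-chloroethyl)oxan-2-yl]-3-(dimethylamino)propanoate
Conditions: LiN(iPr)2 (1.1 equiv), THF, −78 °C; then CH2=NMe2+ I− (1.5 equiv), −78 → 0 °C
Reagents that add atoms: N,N-dimethylmethylideneammonium iodide, C=[N+](C)C.[I-]
Why: Mannich reaction of the lithium ester enolate with the preformed iminium salt, in which the β-alkoxy enolate should be trapped at −78 °C before it can expel the ring oxygen, and the new α-centre (formed as a mixture) is erased in step 6.

Step 6
Reactants: 10 ethyl 2-[(2R,5R)-5-(2-chloroethyl)oxan-2-yl]-3-(dimethylamino)propanoate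
Product: 12 ethyl 2-[(2R,5R)-5-(2-chloroethyl)oxan-2-yl]prop-2-enoate, via quaternary ammonium iodide 11 (not isolated)
Conditions: MeI (3 equiv), CH2Cl2, 23 °C; then K2CO3, H2O/CH2Cl2, 23 °C
Reagents that add atoms: none
Why: N-Methylation to the trimethylammonium salt and E1cB elimination of trimethylamine (Hofmann-type elimination of a Mannich base) unveil the α-methylene ester under conditions too mild to open the ring.

Step 7
Reactants: 12 ethyl 2-[(2R,5R)-5-(2-chloroethyl)oxan-2-yl]prop-2-enoate
Product: 13 ethyl 2-[(2R,5R)-5-(2-iodoethyl)oxan-2-yl]prop-2-enoate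
Conditions: NaI (5 equiv), acetone, 56 °C, BHT (trace), dark
Reagents that add atoms: sodium iodide, [Na+].[I-]
Why: Finkelstein exchange at the unhindered primary chloride gives the iodide required for zinc insertion, while the acrylate is inert to iodide.

Step 8
Reactants: 14 pent-4-yn-1-ol
Product: 16 (4E)-5-iodo-4-methylpent-4-en-1-ol, via alkenylalane 15 (not isolated)
Conditions: AlMe3 (3 equiv), Cp2ZrCl2 (0.25 equiv), CH2Cl2, 0 → 23 °C; then I2, THF, −30 → 0 °C; aqueous work-up
Reagents that add atoms: trimethylaluminium, C[Al](C)C; iodine, [I][I]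
Why: Zirconium-catalysed carboalumination (Negishi carboalumination) adds methyl and aluminium syn across the alkyne with methyl on the internal carbon, and iodinolysis of the C–Al bond with retention fixes the E trisubstituted alkenyl iodide.

Step 9
Reactants: 16 (4E)-5-iodo-4-methylpent-4-en-1-ol
Product: 17 (4E)-5-iodo-4-methylpent-4-enal
Conditions: TEMPO (10 mol %), PhI(OAc)2 (1.1 equiv), CH2Cl2, 23 °C
Reagents that add atoms: none
Why: Oxoammonium-mediated (TEMPO) oxidation of the primary alcohol stops at the aldehyde and does not touch the alkenyl iodide.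

Step 10
Reactants: 18 6-methylhept-5-en-2-one; 19 2,4,6-tri(propan-2-yl)benzenesulfonohydrazide
Product: 20 N'-(6-methylhept-5-en-2-ylidene)-2,4,6-tri(propan-2-yl)benzenesulfonohydrazide
Conditions: HCl (cat.), MeOH, 23 °C
Reagents that add atoms: none
Why: Acid-catalysed condensation of the methyl ketone with the arylsulfonyl hydrazide gives the hydrazone needed for the Shapiro reaction.

Step 11
Reactants: 20 N'-(6-methylhept-5-en-2-ylidene)-2,4,6-tri(propan-2-yl)benzenesulfonohydrazide; 17 (4E)-5-iodo-4-methylpent-4-enal
Product: 22 (1E)-1-iodo-2,10-dimethyl-6-methylideneundeca-1,9-dien-5-ol (racemic), via alkenyllithium 21 (not isolated)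
Conditions: nBuLi (2.1 equiv), THF, −78 → 0 °C; then 17, −78 °C; then H2O
Reagents that add atoms: none
Why: Shapiro reaction, in which the hydrazone dianion forms at the methyl group and loses sulfinate and N2 to give the 2-lithio-1-alkene, which adds to the aldehyde carbonyl at −78 °C faster than it exchanges with the alkenyl iodide; the carbinol is formed racemic and is corrected in steps 12 and 13.

Step 12
Reactants: 22 (1E)-1-iodo-2,10-dimethyl-6-methylideneundeca-1,9-dien-5-ol (racemic)
Product: 23 (1E)-1-iodo-2,10-dimethyl-6-methylideneundeca-1,9-dien-5-one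
Conditions: Dess–Martin periodinane (1.2 equiv), CH2Cl2, 0 → 23 °C
Reagents that add atoms: none
Why: Dess–Martin oxidation of the secondary allylic alcohol gives the α-methylene ketone under neutral conditions that spare the alkenes and the alkenyl iodide.

Step 13
Reactants: 23 (1E)-1-iodo-2,10-dimethyl-6-methylideneundeca-1,9-dien-5-one
Product: 24 (1E,5R)-1-iodo-2,10-dimethyl-6-methylideneundeca-1,9-dien-5-ol
Conditions: (S)-2-methyl-CBS-oxazaborolidine (0.2 equiv), catecholborane (1.5 equiv), PhMe, −78 °C
Reagents that add atoms: none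
Why: Corey–Bakshi–Shibata reduction, in which the α-branched alkenyl group acts as the large substituent so that the (S)-oxazaborolidine delivers hydride to the face giving the (R)-alcohol, while catecholborane at −78 °C does not hydroborate the alkenes.

Step 14
Reactants: 13 ethyl 2-[(2R,5R)-5-(2-iodoethyl)oxan-2-yl]prop-2-enoate; 24 (1E,5R)-1-iodo-2,10-dimethyl-6-methylideneundeca-1,9-dien-5-ol
Product: 26 ethyl 2-[(2R,5S)-5-[(3E,7R)-7-hydroxy-4,12-dimethyl-8-methylidenetrideca-3,11-dien-1-yl]oxan-2-yl]prop-2-enoate, via alkylzinc iodide 25 (not isolated)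
Conditions: Zn dust (activated with BrCH2CH2Br and Me3SiCl), LiCl, THF, 30 °C; then 24 (0.8 equiv), Pd(OAc)2 (3 mol %), SPhos (6 mol %), THF, 23 °C
Reagents that add atoms: none
Why: Negishi coupling, in which zinc inserts into the primary C–I bond and the alkylzinc iodide (tolerant of the ester, the acrylate and, with a fast palladium/biarylphosphine catalyst, the free alcohol) couples with the alkenyl iodide with retention of the E geometry and without touching a stereocentre.

Step 15
Reactants: 26 ethyl 2-[(2R,5S)-5-[(3E,7R)-7-hydroxy-4,12-dimethyl-8-methylidenetrideca-3,11-dien-1-yl]oxan-2-yl]prop-2-enoate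
Product: 27 2-[(2R,5S)-5-[(3E,7R)-7-hydroxy-4,12-dimethyl-8-methylidenetrideca-3,11-dien-1-yl]oxan-2-yl]prop-2-enoic acid
Conditions: LiOH (3 equiv), THF/H2O, 0 → 23 °C; then 1 M HCl to pH 3
Reagents that add atoms: lithium hydroxide, [Li+].[OH-]
Why: Saponification of the ethyl ester by acyl substitution with hydroxide should give the acid without affecting the stereocentres or the alkenes.

**Compound list**

1 | ethyl (3S)-4-chloro-3-hydroxybutanoate | CCOC(=O)C[C@H](O)CCl | starting material
2 | ethyl (3S)-3-hydroxy-4-iodobutanoate | IC[C@@H](O)CC(=O)OCC | intermediate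
3 | 4-chlorobutanal | O=CCCCCl | starting material
4 | formaldehyde | C=O | starting material
5 | 4-chloro-2-methylidenebutanal | C=C(CCCl)C=O | intermediate
6 | ethyl (3R,6RS)-8-chloro-6-formyl-3-hydroxyoctanoate | ClCCC(C=O)CC[C@H](CC(=O)OCC)O | intermediate
7 | ethyl 2-[(2R,5RS,6RS)-5-(2-chloroethyl)-6-hydroxyoxan-2-yl]acetate | ClCCC1CC[C@H](CC(=O)OCC)OC1O | intermediate
8 | ethyl 2-[(2R,5R,6RS)-5-(2-chloroethyl)-6-hydroxyoxan-2-yl]acetate | ClCC[C@H]1CC[C@H](CC(=O)OCC)OC1O | intermediate
9 | ethyl 2-[(2R,5R)-5-(2-chloroethyl)oxan-2-yl]acetate | ClCC[C@H]1CC[C@H](CC(=O)OCC)OC1 | intermediate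
10 | ethyl 2-[(2R,5R)-5-(2-chloroethyl)oxan-2-yl]-3-(dimethylamino)propanoate | ClCC[C@H]1CC[C@H](C(CN(C)C)C(=O)OCC)OC1 | intermediate
11 | 2-[(2R,5R)-5-(2-chloroethyl)oxan-2-yl]-3-ethoxy-N,N,N-trimethyl-3-oxopropan-1-aminium iodide | ClCC[C@H]1CC[C@H](C(C[N+](C)(C)C)C(=O)OCC)OC1.[I-] | intermediate
12 | ethyl 2-[(2R,5R)-5-(2-chloroethyl)oxan-2-yl]prop-2-enoate | ClCC[C@H]1CC[C@H](C(=C)C(=O)OCC)OC1 | intermediate
13 | ethyl 2-[(2R,5R)-5-(2-iodoethyl)oxan-2-yl]prop-2-enoate | ICC[C@H]1CC[C@H](C(=C)C(=O)OCC)OC1 | intermediate
14 | pent-4-yn-1-ol | C#CCCCO | starting material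
15 | dimethylaluminium (4E)-5-(dimethylalumanyl)-4-methylpent-4-en-1-olate | C[Al](C)/C=C(C)/CCCO[Al](C)C | intermediate
16 | (4E)-5-iodo-4-methylpent-4-en-1-ol | OCCC/C(C)=C/I | intermediate
17 | (4E)-5-iodo-4-methylpent-4-enal | O=CCC/C(C)=C/I | intermediate
18 | 6-methylhept-5-en-2-one | CC(=O)CCC=C(C)C | starting material
19 | 2,4,6-tri(propan-2-yl)benzenesulfonohydrazide | NNS(=O)(=O)c1c(C(C)C)cc(C(C)C)cc1C(C)C | starting material
20 | N'-(6-methylhept-5-en-2-ylidene)-2,4,6-tri(propan-2-yl)benzenesulfonohydrazide | CC(CCC=C(C)C)=NNS(=O)(=O)c1c(C(C)C)cc(C(C)C)cc1C(C)C | intermediate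
21 | (6-methylhepta-1,5-dien-2-yl)lithium | [Li]C(=C)CCC=C(C)C | intermediate
22 | (1E)-1-iodo-2,10-dimethyl-6-methylideneundeca-1,9-dien-5-ol (racemic) | C=C(CCC=C(C)C)C(O)CC/C(C)=C/I | intermediate
23 | (1E)-1-iodo-2,10-dimethyl-6-methylideneundeca-1,9-dien-5-one | C=C(CCC=C(C)C)C(=O)CC/C(C)=C/I | intermediate
24 | (1E,5R)-1-iodo-2,10-dimethyl-6-methylideneundeca-1,9-dien-5-ol | C=C(CCC=C(C)C)[C@H](O)CC/C(C)=C/I | intermediate
25 | [2-[(3R,6R)-6-(3-ethoxy-3-oxoprop-1-en-2-yl)oxan-3-yl]ethyl]zinc iodide | I[Zn]CC[C@H]1CC[C@H](C(=C)C(=O)OCC)OC1 | intermediate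
26 | ethyl 2-[(2R,5S)-5-[(3E,7R)-7-hydroxy-4,12-dimethyl-8-methylidenetrideca-3,11-dien-1-yl]oxan-2-yl]prop-2-enoate | C=C(CCC=C(C)C)[C@H](O)CC/C(C)=C/CC[C@H]1CC[C@H](C(=C)C(=O)OCC)OC1 | intermediate
27 | 2-[(2R,5S)-5-[(3E,7R)-7-hydroxy-4,12-dimethyl-8-methylidenetrideca-3,11-dien-1-yl]oxan-2-yl]prop-2-enoic acid | C=C(CCC=C(C)C)[C@H](O)CC/C(C)=C/CC[C@H]1CC[C@H](C(=C)C(=O)O)OC1 | target

**Step count and risks**

Total step count: 15.
Longest linear sequence: 8 steps (steps 1, 3, 4, 5, 6, 7, 14, 15, from compound 1; the same length from compound 3 through step 2).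

Steps most likely to fail:

1) Step 3. The radical chain may be short because the acrolein oligomerizes or the alkyl radical is reduced before it adds. The equilibration may also stop at a modest trans/cis ratio, because only the equatorial preference of one alkyl arm separates the two chairs. Fallback (catalyst control in place of thermodynamic control): it sets out from the unequilibrated lactol mixture 7 and comes back at 9. The mixture 7 is dehydrated (MsCl, Et3N, CH2Cl2, 0 → 40 °C) to the cyclic enol ether ethyl 2-[(2R)-5-(2-chloroethyl)-3,4-dihydro-2H-pyran-2-yl]acetate F1, in which both C5 epimers converge on one compound. Asymmetric hydrogenation of F1 under H2 with a chiral iridium phosphine–oxazoline complex, [Ir(cod)(L*)][B(C6H3(CF3)2)4], the ligand enantiomer being chosen for the trans product, would then set C5 kinetically and give 9.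

2) Step 5. The lithium ester enolate may expel the ring oxygen (E1cB ring opening), or the aminomethylation may stay incomplete. Fallback (methylenation at the aldehyde oxidation level, without a lithium enolate): it sets out from 9 and comes back at 12. Ester 9 is reduced with iBu2AlH (CH2Cl2, −78 °C) to 2-[(2R,5R)-5-(2-chloroethyl)oxan-2-yl]acetaldehyde F2. Treatment with CH2=NMe2+ I− and Et3N (CH2Cl2, 23 °C) should give 2-[(2R,5R)-5-(2-chloroethyl)oxan-2-yl]prop-2-enal F3. Pinnick oxidation (NaClO2, NaH2PO4, 2-methylbut-2-ene, tBuOH/H2O) should give 2-[(2R,5R)-5-(2-chloroethyl)oxan-2-yl]prop-2-enoic acid F4, and O-alkylation with EtI and K2CO3 in DMF gives 12. If a retro-oxa-Michael/oxa-Michael event intervenes at the aldehyde stage, re-closure is expected to favour the same trans ring, because C5 is already fixed.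

3) Step 14. The alkylzinc may be protonated by the free allylic alcohol, the alkylpalladium intermediate may undergo β-hydride elimination, or zinc insertion may be slow. Fallback (coupling before the carbinol is made, so that no protic group is present): it sets out from 13 and 23 and comes back at 26. The alkylzinc iodide 25 made from 13 is coupled under the same palladium catalysis with ketone 23 to give ethyl 2-[(2R,5S)-5-[(3E)-4,12-dimethyl-8-methylidene-7-oxotrideca-3,11-dien-1-yl]oxan-2-yl]prop-2-enoate F5. CBS reduction of F5 ((S)-2-methyl-CBS-oxazaborolidine, catecholborane, PhMe, −78 °C), which should reduce the ketone in preference to the acrylate ester, gives 26.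

Further compounds
F1 | step 3 | ethyl 2-[(2R)-5-(2-chloroethyl)-3,4-dihydro-2H-pyran-2-yl]acetate | ClCCC1=CO[C@@H](CC(=O)OCC)CC1
F2 | step 5 | 2-[(2R,5R)-5-(2-chloroethyl)oxan-2-yl]acetaldehyde | ClCC[C@H]1CC[C@H](CC=O)OC1
F3 | step 5 | 2-[(2R,5R)-5-(2-chloroethyl)oxan-2-yl]prop-2-enal | ClCC[C@H]1CC[C@H](C(=C)C=O)OC1
F4 | step 5 | 2-[(2R,5R)-5-(2-chloroethyl)oxan-2-yl]prop-2-enoic acid | ClCC[C@H]1CC[C@H](C(=C)C(=O)O)OC1
F5 | step 14 | ethyl 2-[(2R,5S)-5-[(3E)-4,12-dimethyl-8-methylidene-7-oxotrideca-3,11-dien-1-yl]oxan-2-yl]prop-2-enoate | C=C(CCC=C(C)C)C(=O)CC/C(C)=C/CC[C@H]1CC[C@H](C(=C)C(=O)OCC)OC1
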